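**Plan**
- Retrosynthesis: the five O-benzyl bonds are cut first, then the aryl–C(=O) bond of ring B (Friedel–Crafts acylation at its one free carbon) and that of ring A (back to an aryl bromide through the aryllithium). Ring B (the methoxy ring) is then opened at its C(H)–C(OH) and C(O-silyl)–C(bridge) bonds to a cyclobutenone and (triisopropylsilyloxy)ethyne.
- The cyclobutenone is cut into methylketene and a benzylic ynol ether, and the ynol ether at its CH2–C(sp) bond into a ring A benzylic bromide and methoxyacetylide.
- Forward: ring A (the trihydroxy ring) is bought as 2-methylphloroglucinol and fitted with CHO, Br and three benzyl ethers. The CH2–C≡C–OMe chain is joined, the four-membered ring is made by ketene [2+2], and ring B is made by benzannulation. The butanoyl groups then enter one per step (ring A from its bromide, ring B by acylation of its free CH) and the benzyl groups leave last, so neither ketone ever meets an acetylide or an organolithium reagent.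
- Enabling feature: in ring B, O-bearing and C-bearing carbons alternate, and the OMe carbon sits between the methyl-bearing and the bridge-bearing carbon. That is the C2–C3–C4 strip of a 2-benzyl-3-methoxy-4-methylcyclobutenone; the remaining arc C(OH)–C(H)–C(O) is the ketene carbonyl plus HC≡C–O–Si, so the three oxygens of ring B arise as OMe, free OH and O-silyl.
- Stereochemistry: the target is achiral; the one stereocentre made on the way (C4 of the racemic cyclobutenone) is erased when ring B aromatises.

Key step: step 10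

Assumption: 3-phenylisoxazole (16) and N-methoxy-N-methylbutanamide (27) are taken as catalogue compounds, and the parent lithium ethynolate is taken to be silylated on oxygen by a bulky silyl triflate as its substituted homologues are.

**Step 1**
Reactants: 1 2-methylphloroglucinol (2-methylbenzene-1,3,5-triol)
Product: 3 2,4,6-trihydroxy-3-methylbenzaldehyde, via iminium chloride 2 (not isolated)
Conditions: POCl3 (1.05 equiv), DMF, EtOAc, 0 °C to rt; then H2O, 50 °C
Reagents that add atoms: N,N-dimethylformamide CN(C)C=O; water O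
Why: Vilsmeier–Haack formylation of a phloroglucinol, in which the two free ring carbons of 1 are equivalent, so that one equivalent of reagent should give a single aldehyde.

**Step 2**
Reactants: 3 2,4,6-trihydroxy-3-methylbenzaldehyde
Product: 4 3-bromo-2,4,6-trihydroxy-5-methylbenzaldehyde
Conditions: NBS (1.0 equiv), THF, −20 to 0 °C, dark
Reagents that add atoms: N-bromosuccinimide O=C1CCC(=O)N1Br
Why: Electrophilic aromatic bromination at the only unsubstituted, triply oxygen-activated ring carbon; the bromine blocks C-benzylation in step 3 and self-alkylation of bromide 7, and marks the site of the ring A butanoyl group.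

**Step 3**
Reactants: 4 3-bromo-2,4,6-trihydroxy-5-methylbenzaldehyde
Product: 5 2,4,6-tris(benzyloxy)-3-bromo-5-methylbenzaldehyde
Conditions: BnBr (4 equiv), K2CO3 (5 equiv), DMF, 60 °C
Reagents that add atoms: benzyl bromide BrCc1ccccc1
Why: Williamson etherification of a fully substituted, electron-poor phloroglucinol, where K2CO3 in DMF should favour O-alkylation over dearomatising C-alkylation.

**Step 4**
Reactants: 5 2,4,6-tris(benzyloxy)-3-bromo-5-methylbenzaldehyde
Product: 6 [2,4,6-tris(benzyloxy)-3-bromo-5-methylphenyl]methanol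
Conditions: NaBH4, THF/MeOH, 0 °C
Reagents that add atoms: none
Why: Borohydride reduction of an aryl aldehyde, to which aryl bromide and benzyl ethers are inert.

**Step 5**
Reactants: 6 [2,4,6-tris(benzyloxy)-3-bromo-5-methylphenyl]methanol
Product: 7 1,3,5-tris(benzyloxy)-2-bromo-4-(bromomethyl)-6-methylbenzene
Conditions: PBr3 (0.4 equiv), pyridine (cat.), Et2O, −10 to 0 °C; used crude at once
Reagents that add atoms: phosphorus tribromide BrP(Br)Br
Why: Conversion of a benzylic alcohol to the bromide through its phosphite ester; the ring has no free position and carries bromine, which should temper ionisation and exclude Friedel–Crafts self-condensation.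

**Step 6**
Reactants: 8 chloroacetaldehyde dimethyl acetal (2-chloro-1,1-dimethoxyethane)
Product: 10 methoxyethyne, via sodium methoxyacetylide 9 (not isolated)
Conditions: NaNH2 (3 equiv), liquid NH3, −33 °C; evaporate NH3; cold saturated aqueous NaCl; distil (bp about 23 °C) into cold THF
Reagents that add atoms: none
Why: Twofold base-induced elimination (HCl, then MeOH) from a chloroacetal with sodium amide, the classical alkoxyacetylene synthesis, the third equivalent of base holding the product as its acetylide until the quench.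

**Step 7**
Reactants: 10 methoxyethyne; 7 1,3,5-tris(benzyloxy)-2-bromo-4-(bromomethyl)-6-methylbenzene
Product: 12 1,3,5-tris(benzyloxy)-2-bromo-4-(3-methoxyprop-2-yn-1-yl)-6-methylbenzene, via lithium methoxyacetylide 11 (not isolated)
Conditions: 10 (2.5 equiv), n-BuLi (2.2 equiv), THF, −78 °C; then 7, DMPU, −78 to 0 °C
Reagents that add atoms: none
Why: SN2 alkylation of a lithium alkoxyacetylide by a reactive benzylic bromide; the acetylide is amine-free, so no N-alkylation competes, and it does not exchange with the aryl bromide.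

**Step 8**
Reactants: 12 1,3,5-tris(benzyloxy)-2-bromo-4-(3-methoxyprop-2-yn-1-yl)-6-methylbenzene; 13 propanoyl chloride
Product: 15 rac-2-{[2,4,6-tris(benzyloxy)-3-bromo-5-methylphenyl]methyl}-3-methoxy-4-methylcyclobut-2-en-1-one, via methylketene 14 (not isolated)
Conditions: 13 (3 equiv, slow addition), Et3N (4 equiv), CH2Cl2, 0 to 40 °C
Reagents that add atoms: none
Why: [2+2] cycloaddition of a ketene made in situ with an ynol ether; the benzyl-bearing alkyne carbon is the nucleophile and attacks the ketene carbonyl carbon, so the methoxy carbon ends next to the CHMe carbon (racemic at C4).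

**Step 9**
Reactants: 16 3-phenylisoxazole
Product: 19 (triisopropylsilyloxy)ethyne, via 5-lithio-3-phenylisoxazole 17 (not isolated), via lithium ethynolate 18 (not isolated)
Conditions: n-BuLi (1.0 equiv), THF, −78 °C, then −30 °C; TIPSOTf (1.05 equiv), −78 °C to rt; distil under reduced pressure
Reagents that add atoms: triisopropylsilyl trifluoromethanesulfonate CC(C)[Si](C(C)C)(C(C)C)OS(=O)(=O)C(F)(F)F
Why: Lithiation at C5 and cycloreversion of the 5-lithioisoxazole to benzonitrile and the lithium ynolate, followed by O-silylation of the ynolate with a bulky silyl triflate, the standard siloxyalkyne synthesis.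

**Step 10**
Reactants: 15 rac-2-{[2,4,6-tris(benzyloxy)-3-bromo-5-methylphenyl]methyl}-3-methoxy-4-methylcyclobut-2-en-1-one; 19 (triisopropylsilyloxy)ethyne
Product: 24 4-{[2,4,6-tris(benzyloxy)-3-bromo-5-methylphenyl]methyl}-3-methoxy-2-methyl-5-[(triisopropylsilyl)oxy]phenol, via vinylketene 20 (not isolated), via vinylcyclobutenone 21 (not isolated), via dienylketene 22 (not isolated), via cyclohexadienone 23 (not isolated)
Conditions: 19 (2.5 equiv, in two portions), toluene (0.5 M), argon, sealed tube, 80 °C then 110 °C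
Reagents that add atoms: none
Why: Heat opens 15 in a conrotatory 4π electrocyclic step to vinylketene 20, whose ketene C=C takes up the siloxyalkyne in a [2+2] to give 21, and 21 opens in a second 4π step to dienylketene 22. Ring B is then closed by a thermal disrotatory 6π electrocyclisation that joins the ketene carbon to the CHMe end of the triene, and dienone 23 tautomerises to phenol 24. The closest known reaction is the Danheiser benzannulation of 3-alkoxycyclobutenones with siloxyalkynes, which gives resorcinol monosilyl ethers. No stereocentre is left, since the racemic centre of 15 and those of 21 and 23 disappear on aromatisation. The one selectivity required is the orientation of the [2+2]: the oxygen lone pair makes the terminal alkyne carbon the nucleophile and the ketene central carbon is the electrophile, so the O-silyl carbon can only bond to the carbon that carries the ring A benzyl group. Nothing but heat is applied, which should leave the aryl bromide and the benzyl ethers of ring A alone.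

**Step 11**
Reactants: 24 4-{[2,4,6-tris(benzyloxy)-3-bromo-5-methylphenyl]methyl}-3-methoxy-2-methyl-5-[(triisopropylsilyl)oxy]phenol
Product: 26 1,3,5-tris(benzyloxy)-2-{[2,4-bis(benzyloxy)-6-methoxy-5-methylphenyl]methyl}-4-bromo-6-methylbenzene, via benzyl ether 25 (not isolated)
Conditions: BnBr (3 equiv), K2CO3, DMF, rt; then CsF (1.5 equiv), 50 °C
Reagents that add atoms: benzyl bromide BrCc1ccccc1
Why: Williamson benzylation of the free phenol, then fluoride cleavage of the aryl silyl ether with benzylation of the phenoxide in the same pot; only one phenoxide is on ring B at a time, which should disfavour C-benzylation at its free carbon.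

**Step 12**
Reactants: 26 1,3,5-tris(benzyloxy)-2-{[2,4-bis(benzyloxy)-6-methoxy-5-methylphenyl]methyl}-4-bromo-6-methylbenzene; 27 N-methoxy-N-methylbutanamide
Product: 30 1-{2,4,6-tris(benzyloxy)-3-{[2,4-bis(benzyloxy)-6-methoxy-5-methylphenyl]methyl}-5-methylphenyl}butan-1-one, via aryllithium 28 (not isolated), via lithium hemiaminal 29 (not isolated)
Conditions: t-BuLi (2.1 equiv), THF, −78 °C, 15 min; then 27 (1.5 equiv), −78 to 0 °C; saturated aqueous NH4Cl
Reagents that add atoms: none
Why: Bromine–lithium exchange at the only halogen of the molecule followed by Weinreb ketone synthesis; the 2,6-dialkoxyaryllithium adds once to the amide and the chelated adduct releases the ketone only on work-up, while the ring B CH is not metalated at −78 °C.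

**Step 13**
Reactants: 30 1-{2,4,6-tris(benzyloxy)-3-{[2,4-bis(benzyloxy)-6-methoxy-5-methylphenyl]methyl}-5-methylphenyl}butan-1-one; 31 butanoic acid
Product: 33 1-{2,4,6-tris(benzyloxy)-3-{[2,4-bis(benzyloxy)-3-butanoyl-6-methoxy-5-methylphenyl]methyl}-5-methylphenyl}butan-1-one, via mixed anhydride 32 (not isolated)
Conditions: 31 (1.5 equiv), (CF3CO)2O (3 equiv), CH2Cl2, 0 °C, 15 min; then 30, 0 °C to rt; cold aqueous NaHCO3
Reagents that add atoms: none
Why: Friedel–Crafts acylation by the mixed anhydride of butanoic and trifluoroacetic acid, a variant free of metal Lewis acids that is established for phloroglucinol triethers; ring B offers a single free carbon, ortho to two benzyloxy groups and para to OMe, whereas ring A is fully substituted and deactivated by its ketone, so one ketone should form.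

**Step 14**
Reactants: 33 1-{2,4,6-tris(benzyloxy)-3-{[2,4-bis(benzyloxy)-3-butanoyl-6-methoxy-5-methylphenyl]methyl}-5-methylphenyl}butan-1-one
Product: 34 Margaspidin
Conditions: H2 (1 atm), Pd/C (10 wt% Pd), EtOAc/MeOH, rt, stopped after uptake of five equivalents
Reagents that add atoms: none
Why: Catalytic hydrogenolysis of five aryl benzyl ethers; the hydrogen-bonded aryl ketones, the methyl ether and the diarylmethane should persist at one atmosphere and room temperature.

**Compound list**
1 | 2-methylphloroglucinol (2-methylbenzene-1,3,5-triol) | Cc1c(O)cc(O)cc1O | starting material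
2 | N-[(2,4,6-trihydroxy-3-methylphenyl)methylidene]-N-methylmethanaminium chloride | C[N+](C)=Cc1c(O)c(C)c(O)cc1O.[Cl-] | intermediate
3 | 2,4,6-trihydroxy-3-methylbenzaldehyde | O=Cc1c(O)c(C)c(O)cc1O | intermediate
4 | 3-bromo-2,4,6-trihydroxy-5-methylbenzaldehyde | O=Cc1c(O)c(C)c(O)c(Br)c1O | intermediate
5 | 2,4,6-tris(benzyloxy)-3-bromo-5-methylbenzaldehyde | O=Cc1c(OCc2ccccc2)c(C)c(OCc2ccccc2)c(Br)c1OCc1ccccc1 | intermediate
6 | [2,4,6-tris(benzyloxy)-3-bromo-5-methylphenyl]methanol | OCc1c(OCc2ccccc2)c(C)c(OCc2ccccc2)c(Br)c1OCc1ccccc1 | intermediate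
7 | 1,3,5-tris(benzyloxy)-2-bromo-4-(bromomethyl)-6-methylbenzene | BrCc1c(OCc2ccccc2)c(C)c(OCc2ccccc2)c(Br)c1OCc1ccccc1 | intermediate
8 | chloroacetaldehyde dimethyl acetal (2-chloro-1,1-dimethoxyethane) | COC(CCl)OC | starting material
9 | sodium methoxyacetylide | [Na+].[C-]#COC | intermediate
10 | methoxyethyne | COC#C | intermediate
11 | lithium methoxyacetylide | [Li]C#COC | intermediate
12 | 1,3,5-tris(benzyloxy)-2-bromo-4-(3-methoxyprop-2-yn-1-yl)-6-methylbenzene | COC#CCc1c(OCc2ccccc2)c(C)c(OCc2ccccc2)c(Br)c1OCc1ccccc1 | intermediate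
13 | propanoyl chloride | CCC(=O)Cl | starting material
14 | methylketene (prop-1-en-1-one) | CC=C=O | intermediate
15 | rac-2-{[2,4,6-tris(benzyloxy)-3-bromo-5-methylphenyl]methyl}-3-methoxy-4-methylcyclobut-2-en-1-one (racemic at C4) | O=C1C(Cc2c(OCc3ccccc3)c(C)c(OCc3ccccc3)c(Br)c2OCc2ccccc2)=C(OC)C1C | intermediate
16 | 3-phenylisoxazole (3-phenyl-1,2-oxazole) | c1ccc(cc1)-c1ccon1 | starting material
17 | 5-lithio-3-phenylisoxazole | [Li]c1cc(-c2ccccc2)no1 | intermediate
18 | lithium ethynolate | [Li+].[O-]C#C | intermediate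
19 | (triisopropylsilyloxy)ethyne | C#CO[Si](C(C)C)(C(C)C)C(C)C | intermediate
20 | (3Z)-2-{[2,4,6-tris(benzyloxy)-3-bromo-5-methylphenyl]methyl}-3-methoxypenta-1,3-dien-1-one | O=C=C(Cc1c(OCc2ccccc2)c(C)c(OCc2ccccc2)c(Br)c1OCc1ccccc1)/C(OC)=C/C | intermediate
21 | rac-4-{[2,4,6-tris(benzyloxy)-3-bromo-5-methylphenyl]methyl}-4-[(1Z)-1-methoxyprop-1-en-1-yl]-3-[(triisopropylsilyl)oxy]cyclobut-2-en-1-one (racemic at C4) | O=C1C=C(O[Si](C(C)C)(C(C)C)C(C)C)C1(Cc1c(OCc2ccccc2)c(C)c(OCc2ccccc2)c(Br)c1OCc1ccccc1)/C(OC)=C/C | intermediate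
22 | (3E,5Z)-4-{[2,4,6-tris(benzyloxy)-3-bromo-5-methylphenyl]methyl}-5-methoxy-3-[(triisopropylsilyl)oxy]hepta-1,3,5-trien-1-one | O=C=C\C(O[Si](C(C)C)(C(C)C)C(C)C)=C(Cc1c(OCc2ccccc2)c(C)c(OCc2ccccc2)c(Br)c1OCc1ccccc1)/C(OC)=C/C | intermediate
23 | rac-4-{[2,4,6-tris(benzyloxy)-3-bromo-5-methylphenyl]methyl}-5-methoxy-6-methyl-3-[(triisopropylsilyl)oxy]cyclohexa-2,4-dien-1-one (racemic at C6) | O=C1C=C(O[Si](C(C)C)(C(C)C)C(C)C)C(Cc2c(OCc3ccccc3)c(C)c(OCc3ccccc3)c(Br)c2OCc2ccccc2)=C(OC)C1C | intermediate
24 | 4-{[2,4,6-tris(benzyloxy)-3-bromo-5-methylphenyl]methyl}-3-methoxy-2-methyl-5-[(triisopropylsilyl)oxy]phenol | Oc1cc(O[Si](C(C)C)(C(C)C)C(C)C)c(Cc2c(OCc3ccccc3)c(C)c(OCc3ccccc3)c(Br)c2OCc2ccccc2)c(OC)c1C | intermediate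
25 | {5-(benzyloxy)-3-methoxy-4-methyl-2-{[2,4,6-tris(benzyloxy)-3-bromo-5-methylphenyl]methyl}phenoxy}triisopropylsilane | COc1c(C)c(OCc2ccccc2)cc(O[Si](C(C)C)(C(C)C)C(C)C)c1Cc1c(OCc2ccccc2)c(C)c(OCc2ccccc2)c(Br)c1OCc1ccccc1 | intermediate
26 | 1,3,5-tris(benzyloxy)-2-{[2,4-bis(benzyloxy)-6-methoxy-5-methylphenyl]methyl}-4-bromo-6-methylbenzene | COc1c(C)c(OCc2ccccc2)cc(OCc2ccccc2)c1Cc1c(OCc2ccccc2)c(C)c(OCc2ccccc2)c(Br)c1OCc1ccccc1 | intermediate
27 | N-methoxy-N-methylbutanamide | CCCC(=O)N(C)OC | starting material
28 | {2,4,6-tris(benzyloxy)-3-{[2,4-bis(benzyloxy)-6-methoxy-5-methylphenyl]methyl}-5-methylphenyl}lithium (the bromine atom of 26 replaced by lithium) | COc1c(C)c(OCc2ccccc2)cc(OCc2ccccc2)c1Cc1c(OCc2ccccc2)c(C)c(OCc2ccccc2)c([Li])c1OCc1ccccc1 | intermediate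
29 | lithium 1-{2,4,6-tris(benzyloxy)-3-{[2,4-bis(benzyloxy)-6-methoxy-5-methylphenyl]methyl}-5-methylphenyl}-1-[methoxy(methyl)amino]butan-1-olate (racemic) | COc1c(C)c(OCc2ccccc2)cc(OCc2ccccc2)c1Cc1c(OCc2ccccc2)c(C)c(OCc2ccccc2)c(C(CCC)(O[Li])N(C)OC)c1OCc1ccccc1 | intermediate
30 | 1-{2,4,6-tris(benzyloxy)-3-{[2,4-bis(benzyloxy)-6-methoxy-5-methylphenyl]methyl}-5-methylphenyl}butan-1-one | COc1c(C)c(OCc2ccccc2)cc(OCc2ccccc2)c1Cc1c(OCc2ccccc2)c(C)c(OCc2ccccc2)c(C(=O)CCC)c1OCc1ccccc1 | intermediate
31 | butanoic acid | CCCC(=O)O | starting material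
32 | butanoic trifluoroacetic anhydride | CCCC(=O)OC(=O)C(F)(F)F | intermediate
33 | 1-{2,4,6-tris(benzyloxy)-3-{[2,4-bis(benzyloxy)-3-butanoyl-6-methoxy-5-methylphenyl]methyl}-5-methylphenyl}butan-1-one | CCCC(=O)c1c(OCc2ccccc2)c(C)c(OCc2ccccc2)c(Cc2c(OCc3ccccc3)c(C(=O)CCC)c(OCc3ccccc3)c(C)c2OC)c1OCc1ccccc1 | intermediate
34 | Margaspidin | CCCC(=O)c1c(O)c(C)c(O)c(Cc2c(O)c(C(=O)CCC)c(O)c(C)c2OC)c1O | target

**Step count**
Total: 14 steps. Longest linear sequence: 12 steps (steps 1–5, 7, 8, 10–14, from 1 to 34); steps 6 and 9 are side branches.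

**Steps most likely to fail**

Step 10. The crowded cyclobutenone may open slowly, so that the terminal siloxyalkyne isomerises to the silylketene or is consumed before it traps the vinylketene, and ketene intermediates may acylate the product phenol. The fallback gives up ring construction for the classical methylene coupling; it sets out from 1 and comes back to the route only at 34. Compound 1 is C-acylated with butanoyl chloride (AlCl3, nitrobenzene, Friedel–Crafts) to 1-(2,4,6-trihydroxy-3-methylphenyl)butan-1-one F1. Part of it is methylated at the non-chelated 4-OH (Me2SO4, 1 equiv, K2CO3, acetone) to 1-(2,6-dihydroxy-4-methoxy-3-methylphenyl)butan-1-one F2. F1 and F2 are then joined with aqueous formaldehyde in dilute KOH at 0 °C, which should give 34 beside the two symmetrical dimers, to be separated by chromatography.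

Step 13. The trifluoroacetic acid that accompanies the acylation may protonate the bridge-bearing carbon of ring B, or the acylating agent may attack it, and either event would cut the diarylmethane; benzyl groups may also begin to leave under the acid. The fallback gives up electrophilic substitution and brings in both ketones through aryllithiums; it sets out from 26 and comes back at 33. Compound 26 is brominated at the free ring B carbon (NBS, MeCN/CH2Cl2, −20 to 0 °C, dark) to 1,3,5-tris(benzyloxy)-2-{[2,4-bis(benzyloxy)-3-bromo-6-methoxy-5-methylphenyl]methyl}-4-bromo-6-methylbenzene F3. Twofold bromine–lithium exchange (t-BuLi, 4.2 equiv, THF, −78 °C) should give the dilithio compound F4, which takes up two molecules of 27 to form the dilithium bis-hemiaminal F5, and aqueous NH4Cl then releases 33.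

Step 9. The ynolate is formed beside one equivalent of benzonitrile, which may capture the lithioisoxazole or the C-nucleophilic ynolate, and the volatile product must be separated from it. The fallback makes the ynolate without a nitrile; it replaces 16 by bought acetylene F6 and comes back to the route at 18. Acetylene is metalated (n-BuLi, THF, −78 °C) to monolithium acetylide F7, and this is oxidised with t-BuOOLi (from t-BuOOH and LiN(SiMe3)2, −78 to −20 °C) to 18, which is silylated with TIPSOTf as in step 9 to give 19.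

**Further compounds**
F1 | step 10 | 1-(2,4,6-trihydroxy-3-methylphenyl)butan-1-one | CCCC(=O)c1c(O)cc(O)c(C)c1O
F2 | step 10 | 1-(2,6-dihydroxy-4-methoxy-3-methylphenyl)butan-1-one (aspidinol) | CCCC(=O)c1c(O)cc(OC)c(C)c1O
F3 | step 13 | 1,3,5-tris(benzyloxy)-2-{[2,4-bis(benzyloxy)-3-bromo-6-methoxy-5-methylphenyl]methyl}-4-bromo-6-methylbenzene | COc1c(C)c(OCc2ccccc2)c(Br)c(OCc2ccccc2)c1Cc1c(OCc2ccccc2)c(C)c(OCc2ccccc2)c(Br)c1OCc1ccccc1
F4 | step 13 | dilithio compound of F3 (both bromine atoms replaced by lithium) | COc1c(C)c(OCc2ccccc2)c([Li])c(OCc2ccccc2)c1Cc1c(OCc2ccccc2)c(C)c(OCc2ccccc2)c([Li])c1OCc1ccccc1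
F5 | step 13 | dilithium bis-hemiaminal (each former C–Br carbon bears C(OLi)(propyl)N(OMe)Me; mixture of diastereomers) | COc1c(C)c(OCc2ccccc2)c(C(CCC)(O[Li])N(C)OC)c(OCc2ccccc2)c1Cc1c(OCc2ccccc2)c(C)c(OCc2ccccc2)c(C(CCC)(O[Li])N(C)OC)c1OCc1ccccc1
F6 | step 9 | acetylene | C#C
F7 | step 9 | lithium acetylide | [Li]C#C
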